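**Retrosynthetic overview**

1. Numbering: ring C1 = carbinol carbon, C2–C3 = the CH2–CH2 pair, C4 = C(CH3)Br, C5 = CHCl, C6 = CH2; side chain C1' (=CH2), C2', C3', C4' (carbinol).
2. Last bond C3'–C4': catalyst-controlled allylboration of 3-methylbut-2-enal with a ring-bound 2-substituted allylboronate, made from a vinyl triflate, itself from a methyl ketone attached at C1 as an acyl anion equivalent.
3. Halogens: C4–Br by Markovnikov HBr addition to an exocyclic C4 methylene, anti to C5–Cl; C5–Cl by invertive displacement of an allylic C5–OH. That carbinol (set by catalysis) first directs the C1 addition, so one centre is relayed to C1 and C4.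
4. The only ring is formed first, in one operation: a double decarboxylative [3+3] annulation of 3-oxopentanedioic acid with 2-formylallyl acetate, C2–C3 by conjugate addition–elimination and C5–C6 by aldol closure.
5. Enabling feature: C1 bears oxygen and is flanked by two CH2 groups, so C6–C1–C2 is an acetone unit whose two α-carbons are each activated once by a carboxyl group lost as CO2; C3–C4(CH3)–C5(Cl) maps onto a 2-formylallyl 1,3-dielectrophile (C3 = acceptor CH2, C5 = aldehyde carbon, the methyl = exocyclic CH2).

Key step: step 2

Assumption: (S)-TRIP in step 9 is taken to give the (S)-carbinol, by analogy with phosphoric acid-catalysed allylborations; the mirror-image catalyst is used if the sense proves opposite. In step 2 the proline enantiomer is chosen to deliver the (R)-carbinol.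

**Step 1**
Reactants: 1 2-methylallyl acetate
Product: 2 2-formylallyl acetate
Conditions: SeO2, 1,4-dioxane, 100 °C
Reagents that add atoms: selenium dioxide, O=[Se]=O
Why: Selenium dioxide allylic oxidation (ene reaction, 2,3-sigmatropic shift, further oxidation) should turn the methyl group of the 1,1-disubstituted alkene into the aldehyde, the acetoxymethyl side being deactivated by its oxygen.

**Step 2**
Reactants: 2 2-formylallyl acetate; 3 3-oxopentanedioic acid
Product: 5 (3R)-3-hydroxy-4-methylidenecyclohexan-1-one, via 6-formyl-3-oxohept-6-enoic acid 4 (not isolated)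
Conditions: proline (20 mol %, in the antipode that leads to the 3R product), NaOAc, DMSO/H2O, 0 °C to rt
Reagents that add atoms: none
Why: Proposed new method: the doubly activated methylene of 3 should add in conjugate fashion to the exocyclic CH2 of enal 2 and expel acetate (SN2'-type addition–elimination, forming C2–C3), the alkylated β-keto acid arm then losing CO2 to give 4; proline should condense with the ketone of 4, the remaining β-keto acid decarboxylating to the terminal enamine, which closes onto the aldehyde (forming C5–C6). The closest known reaction types are the Robinson–Schöpf and Weiss–Cook condensations of 3-oxopentanedioic acid derivatives, the allylation of β-dicarbonyl compounds by Morita–Baylis–Hillman acetates, decarboxylative aldol additions of β-keto acids and the proline-catalysed Hajos–Parrish aldolisation. The single ring closes in a 6-(enolendo)-exo-trig aldol mode. The new carbinol centre (3R in 5, ring C5) should be set by the catalyst, whose carboxylic acid hydrogen-bonds to the aldehyde in a chair-like enamine transition state. The step needs C-alkylation at the CH2 terminus instead of 1,2-addition, aldol instead of conjugate closure onto the new exocyclic methylene, and survival of the β-hydroxy ketone; the soft β-keto acid carbanion, the fact that each carboxyl group fixes where the enol or enamine forms and is then lost, the poor iminium activation of an α-branched enal by a secondary amine, and the buffered near-neutral medium are expected to secure this.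

**Step 3**
Reactants: 5 (3R)-3-hydroxy-4-methylidenecyclohexan-1-one
Product: 6 (3R)-4-methylidene-3-(triethylsilyloxy)cyclohexan-1-one
Conditions: Et3SiCl, imidazole, DMF, 0 °C
Reagents that add atoms: chlorotriethylsilane, CC[Si](Cl)(CC)CC
Why: Standard silylation of the secondary alcohol under mild base should protect the β-hydroxy ketone before it can dehydrate, without touching the stereocentre.

**Step 4**
Reactants: 6 (3R)-4-methylidene-3-(triethylsilyloxy)cyclohexan-1-one; 7 ethyl vinyl ether
Product: 9 1-[(1R,3R)-1-hydroxy-4-methylidene-3-(triethylsilyloxy)cyclohexyl]ethan-1-one, via the 1-ethoxyvinyl carbinol 8 (not isolated)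
Conditions: 7, t-BuLi, THF, −78 to 0 °C; CeCl3, −78 °C; then 6; NH4Cl aq.; cat. (CO2H)2, THF/H2O, 0 °C
Reagents that add atoms: water, O
Why: The cerium reagent from 1-ethoxyvinyllithium (acyl anion equivalent) should add 1,2 to the ketone from the equatorial side, anti to the allylic silyloxy group that prefers the axial position next to the exocyclic methylene, so that the new C1 hydroxyl is cis to the C3 oxygen (1R), and brief oxalic acid treatment should hydrolyse the enol ether to the methyl ketone while keeping the silyl ether.

**Step 5**
Reactants: 9 1-[(1R,3R)-1-hydroxy-4-methylidene-3-(triethylsilyloxy)cyclohexyl]ethan-1-one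
Product: 11 1-[(1R,3R)-1,3-dihydroxy-4-methylidenecyclohexyl]ethenyl trifluoromethanesulfonate, via the silyl-protected vinyl triflate 10 (not isolated)
Conditions: KN(SiMe3)2 (2.2 equiv), THF, −78 °C; PhNTf2; NH4Cl aq.; then PPTS, MeOH, rt
Reagents that add atoms: N-phenylbis(trifluoromethanesulfonimide), O=S(=O)(N(c1ccccc1)S(=O)(=O)C(F)(F)F)C(F)(F)F
Why: Enolisation is possible only toward the methyl group, so the potassium enolate (beside the tertiary alkoxide) should be O-triflated to the vinyl triflate (enol triflate formation), and acidic methanolysis should then remove the triethylsilyl group.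

**Step 6**
Reactants: 11 1-[(1R,3R)-1,3-dihydroxy-4-methylidenecyclohexyl]ethenyl trifluoromethanesulfonate
Product: 12 1-[(1R,3S)-3-chloro-1-hydroxy-4-methylidenecyclohexyl]ethenyl trifluoromethanesulfonate
Conditions: PPh3, Cl3CC(O)CCl3, CH2Cl2, −20 to 0 °C
Reagents that add atoms: hexachloroacetone, ClC(Cl)(Cl)C(=O)C(Cl)(Cl)Cl
Why: Appel-type deoxychlorination should replace the secondary allylic hydroxyl by chloride with SN2 inversion and without allylic transposition (3R to 3S), the hindered tertiary hydroxyl next to the triflate staying untouched.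

**Step 7**
Reactants: 12 1-[(1R,3S)-3-chloro-1-hydroxy-4-methylidenecyclohexyl]ethenyl trifluoromethanesulfonate
Product: 13 1-[(1R,3S,4S)-4-bromo-3-chloro-1-hydroxy-4-methylcyclohexyl]ethenyl trifluoromethanesulfonate
Conditions: HBr (anhydrous), CH2Cl2, −78 to −30 °C
Reagents that add atoms: hydrogen bromide, Br
Why: Ionic Markovnikov hydrobromination: protonation of the exocyclic methylene gives the tertiary C4 cation, bridged by the neighbouring pseudoaxial chlorine, and bromide should open it at the tertiary carbon from the face opposite to chlorine, giving the trans bromochloride with bromine cis to the C1 hydroxyl (4S), while the electron-poor vinyl triflate and the alcohol α to it are not ionised.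

**Step 8**
Reactants: 13 1-[(1R,3S,4S)-4-bromo-3-chloro-1-hydroxy-4-methylcyclohexyl]ethenyl trifluoromethanesulfonate; 14 2-(iodomethyl)-4,4,5,5-tetramethyl-1,3,2-dioxaborolane
Product: 16 (1R,3S,4S)-4-bromo-3-chloro-4-methyl-1-[3-(4,4,5,5-tetramethyl-1,3,2-dioxaborolan-2-yl)prop-1-en-2-yl]cyclohexan-1-ol, via the borylmethylzinc iodide 15 (not isolated)
Conditions: 14, Zn dust, THF, rt (excess Zn removed); then 13, Pd(PPh3)4 (5 mol %), THF, 40 °C
Reagents that add atoms: none
Why: Negishi coupling: zinc inserts into the C–I bond of 14, and zerovalent palladium should couple the α-boryl alkylzinc reagent with the vinyl triflate much faster than it attacks the tertiary C–Br or secondary C–Cl bond (excess zinc is removed first to spare the vicinal dihalide), no stereocentre being touched.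

**Step 9**
Reactants: 16 (1R,3S,4S)-4-bromo-3-chloro-4-methyl-1-[3-(4,4,5,5-tetramethyl-1,3,2-dioxaborolan-2-yl)prop-1-en-2-yl]cyclohexan-1-ol; 17 3-methylbut-2-enal
Product: 18 (1R,3S,4S)-4-bromo-3-chloro-1-[(4S)-4-hydroxy-6-methylhepta-1,5-dien-2-yl]-4-methylcyclohexan-1-ol
Conditions: (S)-TRIP [(S)-3,3'-bis(2,4,6-triisopropylphenyl)-1,1'-binaphthyl-2,2'-diyl hydrogen phosphate] (5 mol %), 4 Å MS, toluene, −30 to 0 °C; aqueous work-up
Reagents that add atoms: none
Why: Chiral phosphoric acid-catalysed allylboration through a chair-like six-membered transition state should join the γ-carbon of the allylboronate to the aldehyde with allylic transposition, creating the 1,1-disubstituted alkene and the C4' carbinol, whose (S) configuration is set by the catalyst.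

**Compound list**

1 | 2-methylallyl acetate | CC(=C)COC(C)=O | starting material
2 | 2-formylallyl acetate | C=C(C=O)COC(C)=O | intermediate
3 | 3-oxopentanedioic acid | OC(=O)CC(=O)CC(O)=O | starting material
4 | 6-formyl-3-oxohept-6-enoic acid | OC(=O)CC(=O)CCC(=C)C=O | intermediate
5 | (3R)-3-hydroxy-4-methylidenecyclohexan-1-one | O=C1CCC(=C)[C@H](O)C1 | intermediate
6 | (3R)-4-methylidene-3-(triethylsilyloxy)cyclohexan-1-one | O=C1CCC(=C)[C@H](O[Si](CC)(CC)CC)C1 | intermediate
7 | ethyl vinyl ether | C=COCC | starting material
8 | (1R,3R)-1-(1-ethoxyethenyl)-4-methylidene-3-(triethylsilyloxy)cyclohexan-1-ol | C=C(OCC)[C@@]1(O)CCC(=C)[C@H](O[Si](CC)(CC)CC)C1 | intermediate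
9 | 1-[(1R,3R)-1-hydroxy-4-methylidene-3-(triethylsilyloxy)cyclohexyl]ethan-1-one | CC(=O)[C@@]1(O)CCC(=C)[C@H](O[Si](CC)(CC)CC)C1 | intermediate
10 | 1-[(1R,3R)-1-hydroxy-4-methylidene-3-(triethylsilyloxy)cyclohexyl]ethenyl trifluoromethanesulfonate | C=C(OS(=O)(=O)C(F)(F)F)[C@@]1(O)CCC(=C)[C@H](O[Si](CC)(CC)CC)C1 | intermediate
11 | 1-[(1R,3R)-1,3-dihydroxy-4-methylidenecyclohexyl]ethenyl trifluoromethanesulfonate | C=C(OS(=O)(=O)C(F)(F)F)[C@@]1(O)CCC(=C)[C@H](O)C1 | intermediate
12 | 1-[(1R,3S)-3-chloro-1-hydroxy-4-methylidenecyclohexyl]ethenyl trifluoromethanesulfonate | C=C(OS(=O)(=O)C(F)(F)F)[C@@]1(O)CCC(=C)[C@@H](Cl)C1 | intermediate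
13 | 1-[(1R,3S,4S)-4-bromo-3-chloro-1-hydroxy-4-methylcyclohexyl]ethenyl trifluoromethanesulfonate | C=C(OS(=O)(=O)C(F)(F)F)[C@@]1(O)CC[C@](C)(Br)[C@@H](Cl)C1 | intermediate
14 | 2-(iodomethyl)-4,4,5,5-tetramethyl-1,3,2-dioxaborolane | ICB1OC(C)(C)C(C)(C)O1 | starting material
15 | iodo[(4,4,5,5-tetramethyl-1,3,2-dioxaborolan-2-yl)methyl]zinc | I[Zn]CB1OC(C)(C)C(C)(C)O1 | intermediate
16 | (1R,3S,4S)-4-bromo-3-chloro-4-methyl-1-[3-(4,4,5,5-tetramethyl-1,3,2-dioxaborolan-2-yl)prop-1-en-2-yl]cyclohexan-1-ol | C=C(CB2OC(C)(C)C(C)(C)O2)[C@@]1(O)CC[C@](C)(Br)[C@@H](Cl)C1 | intermediate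
17 | 3-methylbut-2-enal | CC(C)=CC=O | starting material
18 | (1R,3S,4S)-4-bromo-3-chloro-1-[(4S)-4-hydroxy-6-methylhepta-1,5-dien-2-yl]-4-methylcyclohexan-1-ol | C=C(C[C@H](O)C=C(C)C)[C@@]1(O)CC[C@](C)(Br)[C@@H](Cl)C1 | target

**Step count and risks**

Total step count: 9. Longest linear sequence: 9 steps (1 to 18); compounds 3, 7, 14 and 17 enter directly.

Steps most likely to fail:

Step 2 (proposed new method). The first C–C bond may form by 1,2-addition to the aldehyde instead of conjugate addition–elimination. The ring may close in the conjugate sense onto the new exocyclic methylene instead of by aldol. Enantiofacial discrimination in the aldol closure may be poor, and the β-hydroxy ketone may dehydrate and aromatise. The fallback uses known chemistry and does not set out from a numbered compound: in place of compounds 1 to 4 it starts from commercial 1,4-dioxaspiro[4.5]decan-8-one and comes back at compound 5. The ketone is α-aminoxylated with nitrosobenzene under (S)-proline catalysis to (7R)-7-[(phenylamino)oxy]-1,4-dioxaspiro[4.5]decan-8-one F1. Hydrogenolysis of the N–O bond (H2, Pd/C) gives (7R)-7-hydroxy-1,4-dioxaspiro[4.5]decan-8-one F2. Silylation (Et3SiCl, imidazole) gives (7R)-7-(triethylsilyloxy)-1,4-dioxaspiro[4.5]decan-8-one F3. Wittig methylenation (Ph3P=CH2) gives (7R)-8-methylidene-7-(triethylsilyloxy)-1,4-dioxaspiro[4.5]decane F4. Mild acid (PPTS, acetone/H2O) then removes the ketal and the silyl group to give 5.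

Step 7. The tertiary cation may be captured by the C1 hydroxyl instead of bromide, the allylic chloride may ionise and scramble under HBr, and anti selectivity may be incomplete. The fallback sets out from compound 11 and comes back at compound 13, introducing chlorine and a temporary oxygen bridge together. Reductive 1,3-transposition of the allylic alcohol (Mitsunobu reaction with 2-nitrobenzenesulfonylhydrazide, PPh3 and diethyl azodicarboxylate, then loss of N2 from the allylic diazene) should give 1-[(1R)-1-hydroxy-4-methylcyclohex-3-en-1-yl]ethenyl trifluoromethanesulfonate F5. Chloroetherification with N-chlorosuccinimide, in which the C1 hydroxyl opens the chloronium ion at the tertiary carbon from the opposite face, should give 1-[(1S,2S,4R)-2-chloro-1-methyl-7-oxabicyclo[2.2.1]heptan-4-yl]ethenyl trifluoromethanesulfonate F6, with chlorine anti to the oxygen bridge. BBr3 in CH2Cl2 at −78 °C should then cleave the C4–O bond with chlorine participation and deliver bromide on the oxygen face, giving 13. Any F6 formed in step 7 itself can be carried on the same way.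

Step 4. Facial selectivity may be poor if the silyloxy group is not axial in the reacting conformer, and base-induced β-elimination may compete. The fallback sets out from compound 5 and comes back at compound 9, replacing conformational control by chelation. The free alcohol is converted into its magnesium alkoxide (i-PrMgCl), which bridges to the ketone with the C–O bond axial; (1-ethoxyvinyl)magnesium bromide (from 7, t-BuLi, then MgBr2) then attacks from the open equatorial side. Oxalic acid hydrolysis gives 1-[(1R,3R)-1,3-dihydroxy-4-methylidenecyclohexyl]ethan-1-one F7, whose secondary hydroxyl is silylated selectively (Et3SiCl, imidazole) to give 9.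

Further compounds
F1 | step 2 | (7R)-7-[(phenylamino)oxy]-1,4-dioxaspiro[4.5]decan-8-one | C12(OCCO1)CCC(=O)[C@H](ONc3ccccc3)C2
F2 | step 2 | (7R)-7-hydroxy-1,4-dioxaspiro[4.5]decan-8-one | C12(OCCO1)CCC(=O)[C@H](O)C2
F3 | step 2 | (7R)-7-(triethylsilyloxy)-1,4-dioxaspiro[4.5]decan-8-one | C12(OCCO1)CCC(=O)[C@H](O[Si](CC)(CC)CC)C2
F4 | step 2 | (7R)-8-methylidene-7-(triethylsilyloxy)-1,4-dioxaspiro[4.5]decane | C12(OCCO1)CCC(=C)[C@H](O[Si](CC)(CC)CC)C2
F5 | step 7 | 1-[(1R)-1-hydroxy-4-methylcyclohex-3-en-1-yl]ethenyl trifluoromethanesulfonate | C=C(OS(=O)(=O)C(F)(F)F)[C@@]1(O)CCC(C)=CC1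
F6 | step 7 | 1-[(1S,2S,4R)-2-chloro-1-methyl-7-oxabicyclo[2.2.1]heptan-4-yl]ethenyl trifluoromethanesulfonate | C=C(OS(=O)(=O)C(F)(F)F)[C@]12CC[C@](C)(O1)[C@@H](Cl)C2
F7 | step 4 | 1-[(1R,3R)-1,3-dihydroxy-4-methylidenecyclohexyl]ethan-1-one | CC(=O)[C@@]1(O)CCC(=C)[C@H](O)C1
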